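**Plan** (labdane numbering for the carbon skeleton)

- Retrosynthesis: cut the C15–O palmitate ester and the C4–CH3 bond (ester-enolate methylation), add a temporary ketone at C1, then cut C2–C3 and C5–C10 together; this unzips rings A and B to an acyclic bromo keto ester.
- Enabling feature: in ring A the ester-bearing C4 lies between C3 and C5, so C3–C4(CO2Me)–C5 is a latent 2-(bromomethyl)alk-2-enoate (electrophilic at C5, then at C3); across the ring, C2–C1–C10 becomes a bis-nucleophile once C1 is a ketone.
- The acyclic precursor is cut at C4=C5 (cross-metathesis), C13=C14 (Horner–Wadsworth–Emmons), C1–C2 and C10–C20 (one-carbon additions to an aldehyde) and C6–C7 (allylation), leading back to (R)-limonene, whose ring double bond supplies C1 and C13 on cleavage.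
- Forward: allylate limonene, open its ring, build the three arms on C9; one base-mediated cascade then closes ring B (C5–C10, 6-exo) and ring A (C2–C3, 6-endo); C1=O is removed, C4 is methylated, the silyl ether is exchanged for palmitate.
- Stereochemistry: C9 is C4 of (R)-limonene; C10 and C5 arise in the cascade under control of C9 (both C10 epimers of the precursor converge); C4 by equatorial methylation anti to the axial C10 methyl; 13E from the olefination.

Key step: step 12

Remark: the target is read as the 15-O-palmitate of methyl isocupressate (4S,5R,9S,10R,13E; CO2Me axial on C4, cis to the C10 methyl); atom numbers below are labdane numbers unless a systematic name is given.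

**Route**

Step 1
Reactants: 1 (R)-(+)-limonene; 2 allyl bromide
Product: 4 (4R)-4-(hexa-1,5-dien-2-yl)-1-methylcyclohex-1-ene, via lithiated limonene 3 (not isolated)
Conditions: n-BuLi, TMEDA, neat 1 (2 equiv), rt, 24 h; then THF, 2, −78 °C → rt
Reagents that add atoms: none
Why: kinetic allylic metalation of limonene by n-BuLi·TMEDA takes place at the isopropenyl methyl group, and SN2 alkylation of the symmetrical allyllithium with allyl bromide extends that methyl (future C7) by C6, C5 and a sacrificial CH2 without touching the stereocentre that becomes C9.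

Step 2
Reactants: 4 triene
Product: 5 (4R)-4-(hexa-1,5-dien-2-yl)-1-methyl-7-oxabicyclo[4.1.0]heptane (cis/trans epoxide mixture)
Conditions: mCPBA (1.0 equiv), CH2Cl2, 0 °C
Reagents that add atoms: mCPBA, OOC(=O)c1cccc(Cl)c1
Why: Prilezhaev epoxidation is fastest at the electron-rich trisubstituted ring alkene, so the 1,1-disubstituted and monosubstituted alkenes should survive, and the epoxide diastereomers do not matter because both carbons become carbonyls.

Step 3
Reactants: 5 epoxide
Product: 6 (3R)-3-(hexa-1,5-dien-2-yl)-6-oxoheptanal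
Conditions: H5IO6 (1.2 equiv), THF/H2O, 0 °C
Reagents that add atoms: water, O
Why: periodic acid opens the epoxide to the glycol and cleaves it in the same flask (Malaprade cleavage), giving the aldehyde (future C1) and the methyl ketone (future C13) from both epoxide isomers.

Step 4
Reactants: 6 keto aldehyde
Product: 7 (3S)-3-(hexa-1,5-dien-2-yl)-2-methylidene-6-oxoheptanal
Conditions: CH2=NMe2+ I− (Eschenmoser's salt, 2 equiv), Et3N, CH2Cl2, rt
Reagents that add atoms: N,N-dimethylmethyleneiminium iodide (Eschenmoser's salt), C=[N+](C)C.[I-]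
Why: Mannich-type α-methylenation (aminomethylation, then loss of dimethylamine) is selective for the readily enolised aldehyde over the methyl ketone and places C20 on C10.

Step 5
Reactants: 7 keto enal
Product: 8 (5S,7RS)-5-(hexa-1,5-dien-2-yl)-7-hydroxy-6-methylideneoctan-2-one
Conditions: MeTi(Oi-Pr)3 (1.5 equiv), THF, −50 → 0 °C
Reagents that add atoms: methyltitanium triisopropoxide, C[Ti](OC(C)C)(OC(C)C)OC(C)C
Why: the titanium methyl reagent adds 1,2 to aldehydes but leaves ketones untouched, so C2 is delivered to C1 with the C13 ketone intact, and the new carbinol centre is an inconsequential mixture.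

Step 6
Reactants: 8 hydroxy ketone; 9 triethyl phosphonoacetate
Product: 10 ethyl (2E,6S,8RS)-6-(hexa-1,5-dien-2-yl)-8-hydroxy-3-methyl-7-methylidenenon-2-enoate
Conditions: NaH (2.5 equiv), 9 (1.5 equiv), THF, 0 → 50 °C
Reagents that add atoms: none
Why: Horner–Wadsworth–Emmons olefination of the methyl ketone builds C13=C14 with the E isomer expected to predominate (longer chain trans to the ester), the minor 2Z isomer being removed by chromatography at the stage of diol 11, while the sodium alkoxide of the secondary alcohol is a spectator.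

Step 7
Reactants: 10 hydroxy enoate
Product: 11 (2E,6S,8RS)-6-(hexa-1,5-dien-2-yl)-3-methyl-7-methylidenenon-2-ene-1,8-diol
Conditions: i-Bu2AlH (4 equiv), CH2Cl2, −78 °C; Rochelle salt work-up
Reagents that add atoms: none
Why: 1,2-reduction of the α,β-unsaturated ester by the aluminium hydride gives the E-allylic alcohol (C15) without touching the isolated alkenes.

Step 8
Reactants: 11 diol
Product: 12 (2RS,4S,7E)-9-[tert-butyl(diphenyl)silyl]oxy-4-(hexa-1,5-dien-2-yl)-7-methyl-3-methylidenenon-7-en-2-ol
Conditions: TBDPSCl (1.05 equiv), imidazole, CH2Cl2, 0 °C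
Reagents that add atoms: tert-butyl(chloro)diphenylsilane, CC(C)(C)[Si](Cl)(c1ccccc1)c1ccccc1
Why: the bulky silyl chloride silylates the primary allylic hydroxyl in preference to the hindered secondary one and masks C15–OH against the bases of steps 12 and 15.

Step 9
Reactants: 12 silyl ether alcohol
Product: 13 (4S,7E)-9-[tert-butyl(diphenyl)silyl]oxy-4-(hexa-1,5-dien-2-yl)-7-methyl-3-methylidenenon-7-en-2-one
Conditions: Dess–Martin periodinane (1.3 equiv), CH2Cl2, 0 °C → rt; used without storage
Reagents that add atoms: none
Why: Dess–Martin oxidation converts the secondary allylic alcohol into the α-methylene ketone under near-neutral conditions that should not move the doubly allylic H-9 into conjugation.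

Step 10
Reactants: 13 enone
Product: 14 (3RS,4R,7E)-9-[tert-butyl(diphenyl)silyl]oxy-4-(hexa-1,5-dien-2-yl)-3,7-dimethylnon-7-en-2-one
Conditions: [(Ph3P)CuH]6 (Stryker's reagent, 0.4 equiv), H2O (5 equiv), degassed toluene, rt
Reagents that add atoms: none
Why: the copper hydride hexamer reduces enones by conjugate hydride delivery and leaves isolated alkenes and silyl ethers alone, giving the α-methyl ketone as a C10 epimer mixture that converges in step 12.

Step 11
Reactants: 14 ketone; 15 methyl 2-(bromomethyl)acrylate
Product: 16 methyl (2Z,7R,10E)-2-(bromomethyl)-12-[tert-butyl(diphenyl)silyl]oxy-10-methyl-6-methylidene-7-[(2RS)-3-oxobutan-2-yl]dodeca-2,10-dienoate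
Conditions: second-generation Hoveyda–Grubbs catalyst RuCl2(H2IMes)(=CH-C6H4-2-O-i-Pr) (2 × 5 mol%), 15 (10 equiv), CH2Cl2, 40 °C, argon sparge
Reagents that add atoms: none
Why: olefin cross-metathesis of the only monosubstituted alkene with an α-substituted acrylate (the methacrylate class of partner) should give the trisubstituted alkenoate with the ester trans to the chain, the 1,1-disubstituted C8=C17 and trisubstituted C13=C14 alkenes being too hindered to engage, and either alkene geometry would serve because C4 becomes sp2 again in step 12.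

Step 12
Reactants: 16 bromo keto ester
Product: 18 methyl 15-O-TBDPS-1-oxo-18-norisocupressate (trans-decalin with C1=O, C4-H(CO2Me) as both C4 epimers, C8=CH2, 5α-H, 9α-H, 10β-CH3), via monocyclic acrylate 17 (not isolated)
Conditions: KOt-Bu (1.2 equiv), t-BuOH (2 equiv), THF (5 mM), −40 → 0 °C
Reagents that add atoms: none
Why: Proposed new method: this is an intramolecular, ring-forming version of the α,α'-annulation of a ketone with a 2-(bromomethyl)acrylate (Michael addition, E1cB loss of bromide, second Michael addition), the closest known reaction type being the intermolecular annulation of ketone enolates or enamines with 2-(bromomethyl)acrylates to 4-carboxycyclohexanones, which has not been run with the two partners tethered so that both rings of a decalin form. KOt-Bu/t-BuOH equilibrates the C2 and C10 enolates of 16 (both C10 epimers give the same tetrasubstituted enolate), and only the C10 enolate has a low-barrier exit: 6-exo-trig conjugate addition to C5 closes ring B and forms C5–C10, after which the C4 ester enolate expels bromide to leave acrylate 17. The methyl ketone of 17 is then enolised at C2 by the remaining base and adds 6-endo-trig to the acrylate terminus C3, closing ring A and forming C2–C3, a stage that is catalytic in base. C10 is controlled by the resident C9 stereocentre: in the chair transition state the C9 side chain is equatorial and H-9 eclipses the enolate C10=C1 bond (minimised allylic 1,3-strain), so C5 adds to the face that leaves the C10 methyl axial and anti to H-9. C5 is controlled by the equatorial placement of the alkenoate arm in the same chair, which puts H-5 axial and trans to the C10 methyl and hence gives the trans-decalin, while C4 forms as an epimer mixture that step 15 corrects. The step needs C-attack of C10 on C5 to outrun 1,4-elimination of HBr and intermolecular alkylation and needs the trans ring fusion; the six-membered intramolecular delivery at low temperature and high dilution and the equatorial preference in the chair are what the substrate offers for this.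

Step 13
Reactants: 18 keto ester
Product: 19 C1 tosylhydrazone of 18
Conditions: TsNHNH2 (1.5 equiv), PPTS (10 mol%), EtOH, 60 °C
Reagents that add atoms: 4-methylbenzenesulfonohydrazide, Cc1ccc(cc1)S(=O)(=O)NN
Why: condensation of the ketone with tosylhydrazide gives the hydrazone, the C1 carbonyl being flanked by quaternary C10 but still open on the C2 side.

Step 14
Reactants: 19 tosylhydrazone
Product: 20 methyl 15-O-TBDPS-18-norisocupressate (C1 now CH2; both C4 epimers)
Conditions: catecholborane (3 equiv), CHCl3, 0 °C → rt; then NaOAc·3H2O, 65 °C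
Reagents that add atoms: none
Why: in this mild variant of the Caglioti reduction catecholborane adds hydride to the C=N bond and acetate-induced loss of sulfinate and N2 leaves CH2 at C1 under conditions that spare the ester, the alkenes and the silyl ether.

Step 15
Reactants: 20 ester
Product: 21 methyl 15-O-TBDPS-isocupressate [methyl (13E)-15-[tert-butyl(diphenyl)silyl]oxylabda-8(17),13-dien-19-oate]
Conditions: LiN(i-Pr)2 (1.5 equiv), THF/DMPU, −78 → −30 °C; MeI (5 equiv), −78 → 0 °C
Reagents that add atoms: iodomethane, CI
Why: ester enolate alkylation of the planar C4 enolate should occur from the equatorial α face, away from the axial C10 methyl that shields the β face, which places CH3 equatorial and CO2Me axial (4S) and erases the C4 epimer mixture.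

Step 16
Reactants: 21 silyl ether
Product: 22 methyl isocupressate [methyl (13E)-15-hydroxylabda-8(17),13-dien-19-oate]
Conditions: n-Bu4NF (1.5 equiv), THF, 0 °C → rt
Reagents that add atoms: none
Why: fluoride cleaves the silicon–oxygen bond of the silyl ether while the hindered tertiary methyl ester is inert.

Step 17
Reactants: 22 allylic alcohol; 23 palmitoyl chloride
Product: 24 methyl (13E)-15-(hexadecanoyloxy)labda-8(17),13-dien-19-oate (target)
Conditions: 23 (1.3 equiv), pyridine, DMAP (10 mol%), CH2Cl2, 0 °C → rt
Reagents that add atoms: none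
Why: DMAP-catalysed acylation of the unhindered primary allylic alcohol with the acid chloride gives the palmitate without affecting the C19 ester or the alkenes.

**Compound list**

1 | (R)-(+)-limonene | CC1=CC[C@@H](CC1)C(C)=C | starting material
2 | allyl bromide | C=CCBr | starting material
3 | lithiated limonene (allyllithium at the isopropenyl methyl, TMEDA complex) | CC1=CC[C@@H](CC1)C(=C)C[Li] | intermediate (not isolated)
4 | (4R)-4-(hexa-1,5-dien-2-yl)-1-methylcyclohex-1-ene | CC1=CC[C@@H](CC1)C(=C)CCC=C | intermediate
5 | (4R)-4-(hexa-1,5-dien-2-yl)-1-methyl-7-oxabicyclo[4.1.0]heptane (epoxide mixture) | CC12OC1C[C@@H](CC2)C(=C)CCC=C | intermediate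
6 | (3R)-3-(hexa-1,5-dien-2-yl)-6-oxoheptanal | O=CC[C@@H](CCC(C)=O)C(=C)CCC=C | intermediate
7 | (3S)-3-(hexa-1,5-dien-2-yl)-2-methylidene-6-oxoheptanal | O=CC(=C)[C@@H](CCC(C)=O)C(=C)CCC=C | intermediate
8 | (5S,7RS)-5-(hexa-1,5-dien-2-yl)-7-hydroxy-6-methylideneoctan-2-one | CC(O)C(=C)[C@@H](CCC(C)=O)C(=C)CCC=C | intermediate
9 | triethyl phosphonoacetate | CCOC(=O)CP(=O)(OCC)OCC | starting material
10 | ethyl (2E,6S,8RS)-6-(hexa-1,5-dien-2-yl)-8-hydroxy-3-methyl-7-methylidenenon-2-enoate | CC(O)C(=C)[C@@H](CC/C(C)=C/C(=O)OCC)C(=C)CCC=C | intermediate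
11 | (2E,6S,8RS)-6-(hexa-1,5-dien-2-yl)-3-methyl-7-methylidenenon-2-ene-1,8-diol | CC(O)C(=C)[C@@H](CC/C(C)=C/CO)C(=C)CCC=C | intermediate
12 | (2RS,4S,7E)-9-[tert-butyl(diphenyl)silyl]oxy-4-(hexa-1,5-dien-2-yl)-7-methyl-3-methylidenenon-7-en-2-ol | CC(O)C(=C)[C@@H](CC/C(C)=C/CO[Si](c1ccccc1)(c1ccccc1)C(C)(C)C)C(=C)CCC=C | intermediate
13 | (4S,7E)-9-[tert-butyl(diphenyl)silyl]oxy-4-(hexa-1,5-dien-2-yl)-7-methyl-3-methylidenenon-7-en-2-one | CC(=O)C(=C)[C@@H](CC/C(C)=C/CO[Si](c1ccccc1)(c1ccccc1)C(C)(C)C)C(=C)CCC=C | intermediate
14 | (3RS,4R,7E)-9-[tert-butyl(diphenyl)silyl]oxy-4-(hexa-1,5-dien-2-yl)-3,7-dimethylnon-7-en-2-one | CC(=O)C(C)[C@@H](CC/C(C)=C/CO[Si](c1ccccc1)(c1ccccc1)C(C)(C)C)C(=C)CCC=C | intermediate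
15 | methyl 2-(bromomethyl)acrylate | C=C(CBr)C(=O)OC | starting material
16 | methyl (2Z,7R,10E)-2-(bromomethyl)-12-[tert-butyl(diphenyl)silyl]oxy-10-methyl-6-methylidene-7-[(2RS)-3-oxobutan-2-yl]dodeca-2,10-dienoate | CC(=O)C(C)[C@@H](CC/C(C)=C/CO[Si](c1ccccc1)(c1ccccc1)C(C)(C)C)C(=C)CC/C=C(\CBr)C(=O)OC | intermediate
17 | methyl 2-[(1R,2R,3S)-2-acetyl-3-[(3E)-5-[tert-butyl(diphenyl)silyl]oxy-3-methylpent-3-en-1-yl]-2-methyl-4-methylidenecyclohexyl]prop-2-enoate | C=C1CC[C@@H](C(=C)C(=O)OC)[C@](C)(C(C)=O)[C@H]1CC/C(C)=C/CO[Si](c1ccccc1)(c1ccccc1)C(C)(C)C | intermediate (not isolated)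
18 | methyl 15-O-TBDPS-1-oxo-18-norisocupressate: trans-decalin, C1=O, C4-H(CO2Me) as C4 epimers, C8=CH2, 5α-H, 9α-H, 10β-CH3, (13E) side chain | C=C1CC[C@@H]2[C@](C)(C(=O)CCC2C(=O)OC)[C@H]1CC/C(C)=C/CO[Si](c1ccccc1)(c1ccccc1)C(C)(C)C | intermediate
19 | C1 tosylhydrazone of 18 | C=C1CC[C@@H]2[C@](C)(C(=NNS(=O)(=O)c3ccc(C)cc3)CCC2C(=O)OC)[C@H]1CC/C(C)=C/CO[Si](c1ccccc1)(c1ccccc1)C(C)(C)C | intermediate
20 | methyl 15-O-TBDPS-18-norisocupressate (C4 epimers) | C=C1CC[C@@H]2[C@](C)(CCCC2C(=O)OC)[C@H]1CC/C(C)=C/CO[Si](c1ccccc1)(c1ccccc1)C(C)(C)C | intermediate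
21 | methyl (13E)-15-[tert-butyl(diphenyl)silyl]oxylabda-8(17),13-dien-19-oate | C=C1CC[C@@H]2[C@](C)(CCC[C@]2(C)C(=O)OC)[C@H]1CC/C(C)=C/CO[Si](c1ccccc1)(c1ccccc1)C(C)(C)C | intermediate
22 | methyl isocupressate, methyl (13E)-15-hydroxylabda-8(17),13-dien-19-oate | C=C1CC[C@@H]2[C@](C)(CCC[C@]2(C)C(=O)OC)[C@H]1CC/C(C)=C/CO | intermediate
23 | palmitoyl chloride (hexadecanoyl chloride) | CCCCCCCCCCCCCCCC(=O)Cl | starting material
24 | methyl (13E)-15-(hexadecanoyloxy)labda-8(17),13-dien-19-oate | C=C1CC[C@@H]2[C@](C)(CCC[C@]2(C)C(=O)OC)[C@H]1CC/C(C)=C/COC(=O)CCCCCCCCCCCCCCC | target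

**Step count and risks**

Total step count: 17. Longest linear sequence: 17 steps (1 → 24).

Steps most likely to fail:

1. Step 12 (the labelled step). The free base may dehydrobrominate the allylic bromide in a 1,4 sense, or the enolates may alkylate intermolecularly, faster than C10 adds to C5. The addition may also take the wrong face of C5 and lead into the cis-fused series. Fallback with known chemistry, stepwise and with a regiospecific enolate in the absence of free base: it sets out from enone 13. RhCl(PPh3)3-catalysed 1,4-hydrosilylation with Et3SiH would give the triethylsilyl enol ether F1, in which the enol double bond is fixed between C10 and C1. Cross-metathesis with 15 under the conditions of step 11 would give the bromo ester silyl enol ether F2. n-Bu4N[Ph3SiF2] in THF at −78 °C would unmask the C10 enolate alone and close ring B by Mukaiyama–Michael-type addition and loss of bromide, giving acrylate 17, which is isolated here. A catalytic amount of KOt-Bu in THF/t-BuOH would then close ring A by the 6-endo Michael addition, and the route is rejoined at 18.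

2. Step 11. The ruthenium alkylidene may turn over too slowly with the hindered, electron-poor bromomethyl acrylate, so that self-metathesis of 14 and catalyst decay at the allylic C–Br bond take over. Fallback: it sets out from 14 and moves the halide out of the metathesis step. Cross-metathesis with the smaller, halide-free methyl 2-(hydroxymethyl)acrylate under the same catalyst would give the hydroxymethyl alkenoate F3. Appel bromination (CBr4, PPh3, CH2Cl2, 0 °C) would then convert the primary allylic alcohol into the bromide, and the route is rejoined at 16.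

3. Step 13. Condensation at the C1 carbonyl may stall because of shielding by the quaternary C10 and the C9 side chain, and forcing acidic conditions would erode the allylic silyl ether. Fallback: it sets out from 18 and removes the oxygen by radical deoxygenation instead. NaBH4 in MeOH at 0 °C would give the C1 alcohol F4. NaH, CS2, then MeI in THF would give the S-methyl xanthate F5. Barton–McCombie reduction (n-Bu3SnH at high concentration, AIBN, toluene, 100 °C, to suppress cyclisation of the C1 radical onto C13) would give the C1 methylene compound, and the route is rejoined at 20.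

Further compounds
F1 | step 12 | (4S,7E)-9-[tert-butyl(diphenyl)silyl]oxy-4-(hexa-1,5-dien-2-yl)-3,7-dimethyl-2-(triethylsilyloxy)nona-2,7-diene (enol ether E/Z mixture) | CC(O[Si](CC)(CC)CC)=C(C)[C@@H](CC/C(C)=C/CO[Si](c1ccccc1)(c1ccccc1)C(C)(C)C)C(=C)CCC=C
F2 | step 12 | methyl (2Z,7S,10E)-2-(bromomethyl)-12-[tert-butyl(diphenyl)silyl]oxy-10-methyl-6-methylidene-7-[3-(triethylsilyloxy)but-2-en-2-yl]dodeca-2,10-dienoate | CC(O[Si](CC)(CC)CC)=C(C)[C@@H](CC/C(C)=C/CO[Si](c1ccccc1)(c1ccccc1)C(C)(C)C)C(=C)CC/C=C(\CBr)C(=O)OC
F3 | step 11 | methyl (2E,7R,10E)-12-[tert-butyl(diphenyl)silyl]oxy-2-(hydroxymethyl)-10-methyl-6-methylidene-7-[(2RS)-3-oxobutan-2-yl]dodeca-2,10-dienoate | CC(=O)C(C)[C@@H](CC/C(C)=C/CO[Si](c1ccccc1)(c1ccccc1)C(C)(C)C)C(=C)CC/C=C(\CO)C(=O)OC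
F4 | step 13 | methyl 15-O-TBDPS-1-hydroxy-18-norisocupressate (C1 and C4 epimers) | C=C1CC[C@@H]2[C@](C)(C(O)CCC2C(=O)OC)[C@H]1CC/C(C)=C/CO[Si](c1ccccc1)(c1ccccc1)C(C)(C)C
F5 | step 13 | S-methyl xanthate of F4 at C1–O | C=C1CC[C@@H]2[C@](C)(C(OC(=S)SC)CCC2C(=O)OC)[C@H]1CC/C(C)=C/CO[Si](c1ccccc1)(c1ccccc1)C(C)(C)C
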